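**Retrosynthetic overview**
- All carbons come from 4-hydroxyphenylpyruvic acid 1 (used as its methyl ester 2), phenylpyruvic acid 3 and 3-methylbut-2-enal 4.
- Butenolide (ring A, formed first): cut C2–C3 and O1–C5 of the dihydrofuranone. The boron-bound enediolate of acid 3 adds to the ketone of ester 2 and lactonises to phenol-lactone 5, which sets C2 as (R).
- Pyran (ring B, formed second, same flask): cut C4–C4a and O1–C2 of the benzopyran. The bare phenol of 5 is annulated with 4 to 2H-chromene 6, so no prenylated or chroman-bearing arylpyruvate is needed.
- Last cut: the CH2–CH2 unit of target 7 comes from C3=C4 of chromene 6 by hydrogenation.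

Assumption: the facial sense of the catalyst pair in step 2 cannot be derived from precedent, so the quinine-derived thiourea is written for (R), and its quinidine-derived pseudo-enantiomer replaces it if the first run (rotation and CD against the natural (R) series) shows (S); 2-oxo acids and esters are drawn as keto tautomers.

**Step 1**
Reactants: 1 4-hydroxyphenylpyruvic acid [3-(4-hydroxyphenyl)-2-oxopropanoic acid]
Product: 2 methyl 3-(4-hydroxyphenyl)-2-oxopropanoate
Conditions: KHCO3 (1.0 equiv), MeI (1.2 equiv), DMF, 0 to 25 °C
Reagents that add atoms: iodomethane (MeI), CI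
Why: Carboxylate SN2 O-alkylation works because bicarbonate deprotonates only the carboxylic acid, which is far more acidic than the enol or phenol OH, so MeI gives the methyl ester without O- or C-methylation elsewhere, no base strong enough to start self-aldolisation is present, and no stereocentre is formed.

**Step 2**
Reactants: 2 methyl 3-(4-hydroxyphenyl)-2-oxopropanoate; 3 phenylpyruvic acid (2-oxo-3-phenylpropanoic acid); 4 3-methylbut-2-enal
Product: 6 methyl (R)-2-[(2,2-dimethyl-2H-chromen-6-yl)methyl]-4-hydroxy-5-oxo-3-phenyl-2,5-dihydrofuran-2-carboxylate, via phenol-lactone 5 (not isolated)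
Conditions: Ph2BOH (10 mol%), N-[3,5-bis(trifluoromethyl)phenyl]-N'-[(8α,9S)-6'-methoxycinchonan-9-yl]thiourea (10 mol%), PhMe/CH2Cl2 1:1, 25 °C, 3 (1.3 equiv) added over 10 h by syringe pump; then 4 (2.5 equiv), PhB(OH)2 (1.2 equiv), AcOH, CH2Cl2 distilled off, reflux, Dean–Stark
Reagents that add atoms: none
Why: Proposed new method: only the free acid 3 can condense with Ph2BOH to the anionic five-membered enediolate borinate chelate, which pairs with the protonated quinuclidine of the catalyst while the thiourea N–H bonds hold the keto form of ester 2 through its 1,2-dicarbonyl unit, and because the medium stays acidic (no free amine to enolise 2) and 3 is kept dilute (its own ketone cannot compete as acceptor) the direct aldol addition is cross-selective and takes place on one face of the ketone of 2, setting C2 as (R); the boron-activated acyl group then acylates the new tertiary alcohol (lactonisation, ring A, giving 5 and returning Ph2BOH), and after 4 is added the phenyl boronate of the phenol directs ortho-hydroxyalkylation, dehydration and oxa-6π electrocyclisation to the 2H-pyran (ring B) under acidic conditions that offer no retro-aldol path to scramble C2; the closest known reaction types are the borinic-acid-catalysed direct aldol–lactonisation of pyruvic acids with aldehydes, the cooperative boronic acid/chiral aminothiourea activation of carboxylic acids, the amine–thiourea-catalysed aldol–lactonisation of 2-oxo esters with activated ketones, and the phenylboronic-acid-mediated chromene synthesis from phenols and enals.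

**Step 3**
Reactants: 6 methyl (R)-2-[(2,2-dimethyl-2H-chromen-6-yl)methyl]-4-hydroxy-5-oxo-3-phenyl-2,5-dihydrofuran-2-carboxylate
Product: 7 4'-dehydroxy aspernolide A = methyl (R)-2-[(2,2-dimethylchroman-6-yl)methyl]-4-hydroxy-5-oxo-3-phenyl-2,5-dihydrofuran-2-carboxylate
Conditions: H2 (1 atm), 5% Pd/C, EtOAc, 25 °C
Reagents that add atoms: none
Why: Heterogeneous catalytic hydrogenation saturates the unhindered cis-disubstituted styrenyl C3=C4 bond of the chromene, whereas the tetrasubstituted, phenyl- and carbonyl-conjugated enol double bond of the butenolide is inert at 1 atm, and the quaternary (R) centre carries no hydrogen and is untouched.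

**Compound list**
1 | 4-hydroxyphenylpyruvic acid | O=C(O)C(=O)Cc1ccc(O)cc1 | starting material
2 | methyl 3-(4-hydroxyphenyl)-2-oxopropanoate | COC(=O)C(=O)Cc1ccc(O)cc1 | intermediate
3 | phenylpyruvic acid | O=C(O)C(=O)Cc1ccccc1 | starting material
4 | 3-methylbut-2-enal | CC(C)=CC=O | starting material
5 | phenol-lactone, methyl (R)-4-hydroxy-2-(4-hydroxybenzyl)-5-oxo-3-phenyl-2,5-dihydrofuran-2-carboxylate | COC(=O)[C@]1(Cc2ccc(O)cc2)OC(=O)C(O)=C1c1ccccc1 | intermediate
6 | methyl (R)-2-[(2,2-dimethyl-2H-chromen-6-yl)methyl]-4-hydroxy-5-oxo-3-phenyl-2,5-dihydrofuran-2-carboxylate | COC(=O)[C@]1(Cc2ccc3c(c2)C=CC(C)(C)O3)OC(=O)C(O)=C1c1ccccc1 | intermediate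
7 | 4'-dehydroxy aspernolide A | COC(=O)[C@]1(Cc2ccc3c(c2)CCC(C)(C)O3)OC(=O)C(O)=C1c1ccccc1 | target

Total step count: 3. Longest linear sequence: 3 (1 → 2 → 6 → 7).

**Steps most likely to fail, most risky first**

Step 2. The risks are several:
- Addition of the borinate enediolate to a ketone acceptor is untested.
- The enantioselectivity of the ion pair is untested.
- The tolerance of the second annulation to the first-stage residues is untested.

The fallback replaces asymmetric catalysis by classical resolution and runs the two ring closures apart. It sets out from 2 (plus 3) and comes back at 6. Ph2BOH with catalytic Et3N in place of the chiral amine gives racemic methyl 4-hydroxy-2-(4-hydroxybenzyl)-5-oxo-3-phenyl-2,5-dihydrofuran-2-carboxylate F1, which is isolated. Its acidic enol forms salts with 1-phenylethylamine, using the enantiomer whose salt with the (R)-lactone proves less soluble, and fractional crystallisation gives the 1-phenylethylammonium enolate of the (R)-lactone F2. Dilute HCl releases 5 as an isolated solid. The PhB(OH)2/AcOH annulation with 4 in a separate flask then gives 6.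

Step 1. The risks are stray methylation of the enol or phenol and base-induced self-condensation of the sensitive 2-oxo ester. The fallback masks the ketone during esterification instead of alkylating the carboxylate. It sets out from 1 and comes back at 2. Heating 1 in MeOH with HC(OMe)3 and catalytic H2SO4 esterifies the acid and ketalises the ketone at once. This gives methyl 3-(4-hydroxyphenyl)-2,2-dimethoxypropanoate F3, which cannot enolise and is easy to purify. Aqueous CF3CO2H in CH2Cl2 then unmasks the ketone and gives 2, free of base and alkylating agent and enriched in the keto tautomer that step 2 consumes.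

Step 3. The risks are hydrogenolysis of an allylic C–O bond and slow attack on the butenolide double bond. The fallback builds the saturated ring at the right oxidation level, so no reduction is needed. It sets out from 5 (isolated by working up step 2 before 4 is added) and comes back at 7. Friedel–Crafts ortho-prenylation of the phenol with 2-methylbut-3-en-2-ol and BF3·OEt2 in dioxane gives methyl (R)-4-hydroxy-2-[4-hydroxy-3-(3-methylbut-2-enyl)benzyl]-5-oxo-3-phenyl-2,5-dihydrofuran-2-carboxylate F4. Catalytic p-TsOH in warm PhMe then closes the ether ring by Markovnikov hydroalkoxylation to give 7.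

**Further compounds**
F1 | step 2 | racemic methyl 4-hydroxy-2-(4-hydroxybenzyl)-5-oxo-3-phenyl-2,5-dihydrofuran-2-carboxylate | COC(=O)C1(Cc2ccc(O)cc2)OC(=O)C(O)=C1c1ccccc1
F2 | step 2 | 1-phenylethylammonium enolate of the (R)-lactone (the SMILES omits the configuration of the amine) | COC(=O)[C@]1(Cc2ccc(O)cc2)OC(=O)C([O-])=C1c1ccccc1.CC([NH3+])c1ccccc1
F3 | step 1 | methyl 3-(4-hydroxyphenyl)-2,2-dimethoxypropanoate | COC(=O)C(OC)(OC)Cc1ccc(O)cc1
F4 | step 3 | methyl (R)-4-hydroxy-2-[4-hydroxy-3-(3-methylbut-2-enyl)benzyl]-5-oxo-3-phenyl-2,5-dihydrofuran-2-carboxylate | COC(=O)[C@]1(Cc2ccc(O)c(CC=C(C)C)c2)OC(=O)C(O)=C1c1ccccc1
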